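**Retrosynthetic overview** (labdane numbering: ring A = C1–C5, C10; ring B = C5–C10; C18 = 4α-carboxyl, C19/C20 = 4β/10β-methyls, C17 = exocyclic CH2)
1. Target ⇐ acetylation/saponification/desilylation ⇐ 25 ⇐ reductive 1,3-transposition of the Δ8 allylic alcohol 22 (makes C8=C17, sets 9α-H) ⇐ B-alkyl Suzuki coupling (C12–C13) of diene 15 with the E-vinyl iodide 19.
2. 15 ⇐ Wittig/hydrogenation ⇐ cycloadduct 13 ⇐ Diels–Alder reaction of ring-A diene 9 with ynal 12: ring B is closed in one step by the bonds C7–C8 and C9–C10, which also creates the quaternary centre C10 and brings in C8, C9, C11 and C17.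
3. Enabling feature: in 9 the tetrasubstituted ring-A alkene C5=C10 carries the vinyl group C6=C7 on C5, so C7=C6–C5=C10 is a 1,3-diene whose termini C7 and C10 are the two ring-B atoms still lacking their partners C8 and C9; the formyl carbon (C11) on C9 polarises the alkyne so that C8 bonds to C7.
4. 9 ⇐ enol triflate 8 ⇐ keto ester 4 ⇐ Frater–Seebach methylation of hydroxy ester 1; C4 is the only stereocentre brought in from outside, and C10, C5 and C9 are relayed from it.
5. Ring order: ring A (from 1) first, ring B second (step 7), side chain last.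

Key step: step 7

Remark (assumption): the Frater–Seebach methylation of the dianion of 1 is taken to place the methyl group trans to the C2 oxygen, which gives the (1R) quaternary centre needed for C4; if the opposite sense were found, the enantiomer of 1 would be the starting material.

**Step 1**
Reactants: 1 ethyl (1R,2S)-2-hydroxycyclohexane-1-carboxylate
Product: 3 ethyl (1R,2S)-2-hydroxy-1-methylcyclohexane-1-carboxylate, via Li2 alkoxide-enolate 2 (not isolated)
Conditions: LiN(iPr)2 (2.2 equiv), THF, −50 → −20 °C; MeI, DMPU, −78 → 0 °C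
Reagents that add atoms: iodomethane, CI
Why: Frater–Seebach alkylation, in which the lithium-chelated alkoxide/ester enolate is methylated on the face away from the alkoxide, so the C2 carbinol centre sets the quaternary centre (future C4) before it is erased.

**Step 2**
Reactants: 3 ethyl (1R,2S)-2-hydroxy-1-methylcyclohexane-1-carboxylate
Product: 4 ethyl (1R)-1-methyl-2-oxocyclohexane-1-carboxylate
Conditions: Pr4N[RuO4] (5 mol %), N-methylmorpholine N-oxide, 4 Å sieves, CH2Cl2, 23 °C
Reagents that add atoms: none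
Why: Ley–Griffith oxidation of the secondary alcohol; the quaternary α-centre cannot epimerise.

**Step 3**
Reactants: 4 ethyl (1R)-1-methyl-2-oxocyclohexane-1-carboxylate
Product: 6 ethyl (1R)-1,3-dimethyl-2-oxocyclohexane-1-carboxylate (C3 epimers), via Li enolate 5 (not isolated)
Conditions: LiN(iPr)2 (1.1 equiv), THF, −78 °C; MeI, −78 → 0 °C
Reagents that add atoms: iodomethane, CI
Why: Enolate alkylation at C3, the only enolisable position; its configuration is irrelevant because the carbon becomes sp2 in step 4.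

**Step 4**
Reactants: 6 ethyl (1R)-1,3-dimethyl-2-oxocyclohexane-1-carboxylate
Product: 8 ethyl (1R)-1,3-dimethyl-2-[(trifluoromethanesulfonyl)oxy]cyclohex-2-ene-1-carboxylate, via K enolate 7 (not isolated)
Conditions: KN(SiMe3)2 (1.2 equiv), THF, −78 → 0 °C; PhNTf2, −78 → 23 °C
Reagents that add atoms: N-phenylbis(trifluoromethanesulfonimide), O=S(=O)(N(c1ccccc1)S(=O)(=O)C(F)(F)F)C(F)(F)F
Why: Enol triflate formation from the only possible (tetrasubstituted) enolate.

**Step 5**
Reactants: 8 ethyl (1R)-1,3-dimethyl-2-[(trifluoromethanesulfonyl)oxy]cyclohex-2-ene-1-carboxylate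
Product: 9 ethyl (1R)-2-ethenyl-1,3-dimethylcyclohex-2-ene-1-carboxylate
Conditions: CH2=CHSnBu3, Pd(PPh3)4 (5 mol %), LiCl (3 equiv), THF, 65 °C
Reagents that add atoms: tributyl(ethenyl)stannane, C=C[Sn](CCCC)(CCCC)CCCC
Why: Stille vinylation of the hindered enol triflate gives the ring-A diene C7=C6–C5=C10.

**Step 6**
Reactants: 10 tert-butyldimethyl(prop-2-yn-1-yloxy)silane
Product: 12 4-[(tert-butyldimethylsilyl)oxy]but-2-ynal, via Li acetylide 11 (not isolated)
Conditions: n-BuLi, THF, −78 °C; DMF, −78 → 0 °C; inverse quench into cold aqueous KH2PO4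
Reagents that add atoms: N,N-dimethylformamide, CN(C)C=O
Why: Formylation of a lithium acetylide with DMF, the ynal being released by the buffered inverse quench.

**Step 7**
Reactants: 9 ethyl (1R)-2-ethenyl-1,3-dimethylcyclohex-2-ene-1-carboxylate; 12 4-[(tert-butyldimethylsilyl)oxy]but-2-ynal
Product: 13 ethyl 17-[(tert-butyldimethylsilyl)oxy]-11-oxo-12,13,14,15,16-pentanorlabda-5,8-dien-18-oate (4α-CO2Et, 4β-CH3, 10β-CH3)
Conditions: 12 (1.3 equiv), BF3·OEt2 (0.3 equiv), CH2Cl2, −78 → −30 °C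
Reagents that add atoms: none
Why: The BF3-activated ynal and the diene should combine in a concerted, asynchronous [4+2] cycloaddition of normal electron demand, the reaction type long used to build the drimane nucleus from 2,6,6-trimethyl-1-vinylcyclohexene and acetylenic dienophiles. Six-membered ring B is closed in the cycloaddition mode by the two new bonds C7–C8 and C9–C10, the bond C7–C8 being the more advanced in the transition state. The regioselectivity needed (C7 to C8, C10 to C9) should follow from polarisation: the unsubstituted terminus C7 carries the largest HOMO coefficient of the 1,1,2-trialkyl diene and C8, beta to the formyl group, the largest LUMO coefficient. The one new stereocentre, quaternary C10, is controlled by the C4 stereocentre of 9: in the s-cis diene the C4 methyl should sit pseudoaxial on the β-face while the flat ester takes the in-plane position next to the vinyl group, so the dienophile adds on the α-face and the C10 methyl ends cis to the C4 methyl. An alkyne dienophile raises no endo/exo question, and the 1,4-diene product cannot aromatise because C10 is quaternary. Facial selectivity is the selectivity this step depends on most, and the low temperature of the catalysed reaction serves it.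

**Step 8**
Reactants: 13 ethyl 17-[(tert-butyldimethylsilyl)oxy]-11-oxo-12,13,14,15,16-pentanorlabda-5,8-dien-18-oate
Product: 14 ethyl 17-[(tert-butyldimethylsilyl)oxy]-11-oxo-12,13,14,15,16-pentanor-5α-labd-8-en-18-oate
Conditions: H2 (3 atm), 10% Pd/C, EtOAc, 23 °C
Reagents that add atoms: none
Why: Heterogeneous syn-hydrogenation of the trisubstituted C5=C6 bond from the α-face, anti to the axial C4 and C10 methyl groups, should set 5α-H (trans-decalin) as in the drimane series, while the tetrasubstituted, formyl-conjugated C8=C9 bond is spared.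

**Step 9**
Reactants: 14 ethyl 17-[(tert-butyldimethylsilyl)oxy]-11-oxo-12,13,14,15,16-pentanor-5α-labd-8-en-18-oate
Product: 15 ethyl 17-[(tert-butyldimethylsilyl)oxy]-13,14,15,16-tetranor-5α-labda-8,11-dien-18-oate
Conditions: Ph3PCH3Br, KOtBu, THF, 0 → 23 °C
Reagents that add atoms: methyltriphenylphosphonium bromide, C[P+](c1ccccc1)(c1ccccc1)c1ccccc1.[Br-]
Why: Wittig methylenation of the hindered conjugated aldehyde adds C12 and gives the C8=C9–C11=C12 diene used for chain extension.

**Step 10**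
Reactants: 16 but-2-yn-1-ol
Product: 17 (but-2-yn-1-yloxy)(tert-butyl)diphenylsilane
Conditions: tBuPh2SiCl, imidazole, DMF, 23 °C
Reagents that add atoms: tert-butyl(chloro)diphenylsilane, CC(C)(C)[Si](Cl)(c1ccccc1)c1ccccc1
Why: Standard silylation of a primary alcohol.

**Step 11**
Reactants: 17 (but-2-yn-1-yloxy)(tert-butyl)diphenylsilane
Product: 19 tert-butyl{[(2E)-3-iodobut-2-en-1-yl]oxy}diphenylsilane, via alkenyl-Zr(Cl)Cp2 species 18 (not isolated)
Conditions: Cp2Zr(H)Cl (1.5 equiv), THF, 23 → 45 °C; I2, 0 °C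
Reagents that add atoms: iodine, II
Why: Hydrozirconation–iodination: syn addition puts zirconium on the methyl-bearing alkyne carbon, remote from the bulky silyloxymethyl group, and iodinolysis with retention gives the E-iodide.

**Step 12**
Reactants: 15 ethyl 17-[(tert-butyldimethylsilyl)oxy]-13,14,15,16-tetranor-5α-labda-8,11-dien-18-oate; 19 tert-butyl{[(2E)-3-iodobut-2-en-1-yl]oxy}diphenylsilane
Product: 21 ethyl 17-[(tert-butyldimethylsilyl)oxy]-15-[(tert-butyldiphenylsilyl)oxy]labda-8,13E-dien-18-oate, via B-alkyl-9-BBN adduct 20 (not isolated)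
Conditions: 9-BBN, THF, 0 → 40 °C; then 19, PdCl2(dppf) (5 mol %), AsPh3, Cs2CO3, DMF/H2O, 23 °C
Reagents that add atoms: none
Why: Anti-Markovnikov hydroboration of the only monosubstituted alkene followed by B-alkyl Suzuki–Miyaura coupling should form C12–C13 with retention of the E geometry of 19.

**Step 13**
Reactants: 21 ethyl 17-[(tert-butyldimethylsilyl)oxy]-15-[(tert-butyldiphenylsilyl)oxy]labda-8,13E-dien-18-oate
Product: 22 ethyl 15-[(tert-butyldiphenylsilyl)oxy]-17-hydroxylabda-8,13E-dien-18-oate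
Conditions: HF·pyridine, pyridine, THF, 0 → 23 °C
Reagents that add atoms: none
Why: Selective desilylation, the primary TBS ether being cleaved faster than the TBDPS ether under buffered HF.

**Step 14**
Reactants: 22 ethyl 15-[(tert-butyldiphenylsilyl)oxy]-17-hydroxylabda-8,13E-dien-18-oate
Product: 25 ethyl 15-[(tert-butyldiphenylsilyl)oxy]labda-8(17),13E-dien-18-oate (9α-H), via N-allyl sulfonylhydrazide 23 (not isolated), via allylic diazene 24 (not isolated)
Conditions: 2-nitrobenzenesulfonylhydrazide, PPh3, diethyl azodicarboxylate, THF, −30 °C; then 23 °C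
Reagents that add atoms: none
Why: Myers reductive 1,3-transposition: Mitsunobu N-alkylation, loss of the sulfinic acid and sigmatropic loss of N2 from the allylic diazene move the alkene to C8=C17 and deliver hydrogen to C9 on the less hindered α-face (anti to the axial C10 methyl), setting 9α-H.

**Step 15**
Reactants: 25 ethyl 15-[(tert-butyldiphenylsilyl)oxy]labda-8(17),13E-dien-18-oate
Product: 26 ethyl 15-hydroxylabda-8(17),13E-dien-18-oate
Conditions: Bu4NF, THF, 23 °C
Reagents that add atoms: none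
Why: Fluoride desilylation of the TBDPS ether.

**Step 16**
Reactants: 26 ethyl 15-hydroxylabda-8(17),13E-dien-18-oate
Product: 27 15-hydroxylabda-8(17),13E-dien-18-oic acid
Conditions: KOH (excess), EtOH/H2O, 80 °C; then 1 M HCl to pH 3
Reagents that add atoms: potassium hydroxide, [K+].[OH-]
Why: Saponification of the hindered but equatorial ethyl ester; no base-sensitive centre is present.

**Step 17**
Reactants: 27 15-hydroxylabda-8(17),13E-dien-18-oic acid
Product: 29 15-acetoxylabda-8(17),13E-dien-18-oic acid (target), via mixed acetic anhydride 28 (not isolated)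
Conditions: Ac2O, pyridine, 4-(dimethylamino)pyridine (cat.), CH2Cl2, 0 → 23 °C; then THF/H2O, 23 °C
Reagents that add atoms: acetic anhydride, CC(=O)OC(C)=O
Why: O-Acetylation of the primary allylic alcohol; any mixed anhydride formed at the hindered acid should be hydrolysed at its acetyl carbonyl in the aqueous stage.

**Compound list**
1 | ethyl (1R,2S)-2-hydroxycyclohexane-1-carboxylate | O[C@H]1CCCC[C@H]1C(=O)OCC | starting material
2 | Li2 alkoxide-enolate of 1 (O-lithio carbinol, lithium ester enolate) | [Li]O[C@H]1CCCCC1=C(O[Li])OCC | intermediate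
3 | ethyl (1R,2S)-2-hydroxy-1-methylcyclohexane-1-carboxylate | O[C@H]1CCCC[C@@]1(C)C(=O)OCC | intermediate
4 | ethyl (1R)-1-methyl-2-oxocyclohexane-1-carboxylate | O=C1CCCC[C@@]1(C)C(=O)OCC | intermediate
5 | Li enolate of 4 | [Li]OC1=CCCC[C@@]1(C)C(=O)OCC | intermediate
6 | ethyl (1R)-1,3-dimethyl-2-oxocyclohexane-1-carboxylate (C3 epimers) | O=C1C(C)CCC[C@@]1(C)C(=O)OCC | intermediate
7 | K enolate of 6 | [K]OC1=C(C)CCC[C@@]1(C)C(=O)OCC | intermediate
8 | ethyl (1R)-1,3-dimethyl-2-[(trifluoromethanesulfonyl)oxy]cyclohex-2-ene-1-carboxylate | O=S(=O)(OC1=C(C)CCC[C@@]1(C)C(=O)OCC)C(F)(F)F | intermediate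
9 | ethyl (1R)-2-ethenyl-1,3-dimethylcyclohex-2-ene-1-carboxylate | C=CC1=C(C)CCC[C@@]1(C)C(=O)OCC | intermediate
10 | tert-butyldimethyl(prop-2-yn-1-yloxy)silane | C#CCO[Si](C)(C)C(C)(C)C | starting material
11 | Li acetylide of 10 | [Li]C#CCO[Si](C)(C)C(C)(C)C | intermediate
12 | 4-[(tert-butyldimethylsilyl)oxy]but-2-ynal | O=CC#CCO[Si](C)(C)C(C)(C)C | intermediate
13 | ethyl 17-[(tert-butyldimethylsilyl)oxy]-11-oxo-12,13,14,15,16-pentanorlabda-5,8-dien-18-oate | CC(C)(C)[Si](C)(C)OCC1=C(C=O)[C@@]2(C)CCC[C@@](C)(C(=O)OCC)C2=CC1 | intermediate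
14 | ethyl 17-[(tert-butyldimethylsilyl)oxy]-11-oxo-12,13,14,15,16-pentanor-5α-labd-8-en-18-oate | CC(C)(C)[Si](C)(C)OCC1=C(C=O)[C@@]2(C)CCC[C@@](C)(C(=O)OCC)[C@@H]2CC1 | intermediate
15 | ethyl 17-[(tert-butyldimethylsilyl)oxy]-13,14,15,16-tetranor-5α-labda-8,11-dien-18-oate | CC(C)(C)[Si](C)(C)OCC1=C(C=C)[C@@]2(C)CCC[C@@](C)(C(=O)OCC)[C@@H]2CC1 | intermediate
16 | but-2-yn-1-ol | CC#CCO | starting material
17 | (but-2-yn-1-yloxy)(tert-butyl)diphenylsilane | CC#CCO[Si](c1ccccc1)(c1ccccc1)C(C)(C)C | intermediate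
18 | (E)-[4-(tert-butyldiphenylsilyloxy)but-2-en-2-yl]Zr(Cl)Cp2 | C/C(=C\CO[Si](c1ccccc1)(c1ccccc1)C(C)(C)C)[Zr](Cl)(C1C=CC=C1)C1C=CC=C1 | intermediate
19 | tert-butyl{[(2E)-3-iodobut-2-en-1-yl]oxy}diphenylsilane | C/C(I)=C\CO[Si](c1ccccc1)(c1ccccc1)C(C)(C)C | intermediate
20 | 12-(9-borabicyclo[3.3.1]nonan-9-yl) adduct of 15 | CC(C)(C)[Si](C)(C)OCC1=C(CCB3C4CCCC3CCC4)[C@@]2(C)CCC[C@@](C)(C(=O)OCC)[C@@H]2CC1 | intermediate
21 | ethyl 17-[(tert-butyldimethylsilyl)oxy]-15-[(tert-butyldiphenylsilyl)oxy]labda-8,13E-dien-18-oate | CC(C)(C)[Si](C)(C)OCC1=C(CC/C(C)=C/CO[Si](c3ccccc3)(c3ccccc3)C(C)(C)C)[C@@]2(C)CCC[C@@](C)(C(=O)OCC)[C@@H]2CC1 | intermediate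
22 | ethyl 15-[(tert-butyldiphenylsilyl)oxy]-17-hydroxylabda-8,13E-dien-18-oate | OCC1=C(CC/C(C)=C/CO[Si](c3ccccc3)(c3ccccc3)C(C)(C)C)[C@@]2(C)CCC[C@@](C)(C(=O)OCC)[C@@H]2CC1 | intermediate
23 | N-(C17-allyl)-N-(2-nitrobenzenesulfonyl)hydrazine derived from 22 | NN(CC1=C(CC/C(C)=C/CO[Si](c3ccccc3)(c3ccccc3)C(C)(C)C)[C@@]2(C)CCC[C@@](C)(C(=O)OCC)[C@@H]2CC1)S(=O)(=O)c1ccccc1[N+](=O)[O-] | intermediate
24 | C17 monoalkyl diazene derived from 23 | N=NCC1=C(CC/C(C)=C/CO[Si](c3ccccc3)(c3ccccc3)C(C)(C)C)[C@@]2(C)CCC[C@@](C)(C(=O)OCC)[C@@H]2CC1 | intermediate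
25 | ethyl 15-[(tert-butyldiphenylsilyl)oxy]labda-8(17),13E-dien-18-oate | C=C1CC[C@@H]2[C@](C)(CCC[C@@]2(C)C(=O)OCC)[C@H]1CC/C(C)=C/CO[Si](c3ccccc3)(c3ccccc3)C(C)(C)C | intermediate
26 | ethyl 15-hydroxylabda-8(17),13E-dien-18-oate | C=C1CC[C@@H]2[C@](C)(CCC[C@@]2(C)C(=O)OCC)[C@H]1CC/C(C)=C/CO | intermediate
27 | 15-hydroxylabda-8(17),13E-dien-18-oic acid | C=C1CC[C@@H]2[C@](C)(CCC[C@@]2(C)C(=O)O)[C@H]1CC/C(C)=C/CO | intermediate
28 | acetic 15-acetoxylabda-8(17),13E-dien-18-oic anhydride | C=C1CC[C@@H]2[C@](C)(CCC[C@@]2(C)C(=O)OC(C)=O)[C@H]1CC/C(C)=C/COC(C)=O | intermediate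
29 | 15-acetoxylabda-8(17),13E-dien-18-oic acid = (1R,4aR,5S,8aR)-5-[(3E)-5-(acetyloxy)-3-methylpent-3-en-1-yl]-1,4a-dimethyl-6-methylidenedecahydronaphthalene-1-carboxylic acid | C=C1CC[C@@H]2[C@](C)(CCC[C@@]2(C)C(=O)O)[C@H]1CC/C(C)=C/COC(C)=O | target

**Step count and risks**
Total step count: 17. Longest linear sequence: 14 steps (1–5, 7–9, 12–17).

The three steps most likely to fail:

Step 7. The ynal may add with too little π-facial discrimination (addition on the face of the C4 methyl gives the C10 epimer). If bonding at the fully substituted C10 lags, regiocontrol may also be lost and the diene may oligomerise under the Lewis acid. The fallback sets out from 9 and delivers the dienophile intramolecularly from C18. Reduction of 9 (LiAlH4, Et2O, 0 °C) should give [(1R)-2-ethenyl-1,3-dimethylcyclohex-2-en-1-yl]methanol F1. Carboxylation of 11 (CO2, THF, −78 °C) gives 4-[(tert-butyldimethylsilyl)oxy]but-2-ynoic acid F2. Esterification of the two (N,N'-dicyclohexylcarbodiimide, 4-(dimethylamino)pyridine, CH2Cl2) gives [(1R)-2-ethenyl-1,3-dimethylcyclohex-2-en-1-yl]methyl 4-[(tert-butyldimethylsilyl)oxy]but-2-ynoate F3. Its thermal type 2 intramolecular Diels–Alder reaction (o-dichlorobenzene, 150–180 °C) can only join C9 to C10 from the α-face and C8 to C7, and should give the bridged lactone 17-[(tert-butyldimethylsilyl)oxy]-12,13,14,15,16-pentanorlabda-5,8-dien-11,18-olide F4. Reduction with iBu2AlH (CH2Cl2, −78 °C) opens it to 17-[(tert-butyldimethylsilyl)oxy]-18-hydroxy-12,13,14,15,16-pentanorlabda-5,8-dien-11-al F5. Hydrogenation as in step 8 gives 17-[(tert-butyldimethylsilyl)oxy]-18-hydroxy-12,13,14,15,16-pentanor-5α-labd-8-en-11-al F6, and methylenation as in step 9 gives 17-[(tert-butyldimethylsilyl)oxy]-13,14,15,16-tetranor-5α-labda-8,11-dien-18-ol F7. Oxidation with PhI(OAc)2 and catalytic TEMPO in MeCN/H2O gives 17-[(tert-butyldimethylsilyl)oxy]-13,14,15,16-tetranor-5α-labda-8,11-dien-18-oic acid F8, and EtI/K2CO3 (DMF) brings the sequence back to the route at 15.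

Step 8. Hydrogen may be delivered to the β-face (cis ring fusion), or palladium may isomerise the 1,4-diene and reduce the enal or cleave the allylic C–O bond. The fallback sets out from 13. Base-mediated isomerisation (1,8-diazabicyclo[5.4.0]undec-7-ene, toluene, 80 °C) should give the fully conjugated ethyl 17-[(tert-butyldimethylsilyl)oxy]-11-oxo-12,13,14,15,16-pentanor-5α-labda-6,8-dien-18-oate F9, in which C5 is set by protonation under thermodynamic control (trans ring fusion). The now unhindered disubstituted C6=C7 bond is then hydrogenated (H2, Pd/C, EtOAc, 23 °C), which returns to the route at 14.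

Step 14. The Mitsunobu step at the hindered allylic alcohol may divert to SN2' or elimination products, or the diazene may deliver hydrogen to the β-face of C9. The fallback sets out from 22. Methyl chloroformate and pyridine (CH2Cl2, 0 °C) give ethyl 15-[(tert-butyldiphenylsilyl)oxy]-17-[(methoxycarbonyl)oxy]labda-8,13E-dien-18-oate F10. Formate reduction of the derived allylpalladium complex (Pd(OAc)2, PBu3, HCO2H/Et3N, dioxane, 23–60 °C) transfers hydride to the more substituted terminus C9 on the less hindered α-face, which returns to the route at 25.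

**Further compounds**
F1 | step 7 | [(1R)-2-ethenyl-1,3-dimethylcyclohex-2-en-1-yl]methanol | C=CC1=C(C)CCC[C@@]1(C)CO
F2 | step 7 | 4-[(tert-butyldimethylsilyl)oxy]but-2-ynoic acid | O=C(O)C#CCO[Si](C)(C)C(C)(C)C
F3 | step 7 | [(1R)-2-ethenyl-1,3-dimethylcyclohex-2-en-1-yl]methyl 4-[(tert-butyldimethylsilyl)oxy]but-2-ynoate | C=CC1=C(C)CCC[C@@]1(C)COC(=O)C#CCO[Si](C)(C)C(C)(C)C
F4 | step 7 | 17-[(tert-butyldimethylsilyl)oxy]-12,13,14,15,16-pentanorlabda-5,8-dien-11,18-olide | CC(C)(C)[Si](C)(C)OCC1=C2C(=O)OC[C@]3(C)CCC[C@@]2(C)C3=CC1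
F5 | step 7 | 17-[(tert-butyldimethylsilyl)oxy]-18-hydroxy-12,13,14,15,16-pentanorlabda-5,8-dien-11-al | CC(C)(C)[Si](C)(C)OCC1=C(C=O)[C@@]2(C)CCC[C@@](C)(CO)C2=CC1
F6 | step 7 | 17-[(tert-butyldimethylsilyl)oxy]-18-hydroxy-12,13,14,15,16-pentanor-5α-labd-8-en-11-al | CC(C)(C)[Si](C)(C)OCC1=C(C=O)[C@@]2(C)CCC[C@@](C)(CO)[C@@H]2CC1
F7 | step 7 | 17-[(tert-butyldimethylsilyl)oxy]-13,14,15,16-tetranor-5α-labda-8,11-dien-18-ol | CC(C)(C)[Si](C)(C)OCC1=C(C=C)[C@@]2(C)CCC[C@@](C)(CO)[C@@H]2CC1
F8 | step 7 | 17-[(tert-butyldimethylsilyl)oxy]-13,14,15,16-tetranor-5α-labda-8,11-dien-18-oic acid | CC(C)(C)[Si](C)(C)OCC1=C(C=C)[C@@]2(C)CCC[C@@](C)(C(=O)O)[C@@H]2CC1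
F9 | step 8 | ethyl 17-[(tert-butyldimethylsilyl)oxy]-11-oxo-12,13,14,15,16-pentanor-5α-labda-6,8-dien-18-oate | CC(C)(C)[Si](C)(C)OCC1=C(C=O)[C@@]2(C)CCC[C@@](C)(C(=O)OCC)[C@@H]2C=C1
F10 | step 14 | ethyl 15-[(tert-butyldiphenylsilyl)oxy]-17-[(methoxycarbonyl)oxy]labda-8,13E-dien-18-oate | COC(=O)OCC1=C(CC/C(C)=C/CO[Si](c3ccccc3)(c3ccccc3)C(C)(C)C)[C@@]2(C)CCC[C@@](C)(C(=O)OCC)[C@@H]2CC1
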